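## Retrosynthetic overview

1. The target comes from reductive removal of two acetates and one pivalate from a 2,3-trans-3,4-cis flavan hydroxy-acetate.
2. Ring C (six-membered) comes from ring expansion of a trans-2-aryl-2,3-dihydrobenzofuran-3-carbaldehyde: the ring A carbon shifts from C3 to the activated formyl carbon, and the new C4 acetate captures C3 as an acetoxonium, so O3 and O4 end up cis.
3. The dihydrobenzofuran comes from an enantioselective Pd-catalysed oxyarylation of a ring B cinnamaldehyde acetal with a ring A o-iodophenol (C3–aryl and C2–O bonds in one step).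
4. The ring A piece comes from resorcinol (MOM ethers, meta C–H borylation/oxidation, O-methylation, two directed lithiations for prenyl and iodine); the ring B piece comes from 4-iodophenol and acrolein dimethyl acetal (Heck).
5. Ring order: rings A and B are bought as benzenes; the five-membered O-ring is built first and then expanded to ring C.

Assumption: the sense of induction of the chiral ligand in step 9 cannot be predicted with certainty; the ligand enantiomer found by screening to give the (2S,3S) dihydrobenzofuran is the one used.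

## Route

Step 1
Reactants: 1 resorcinol (benzene-1,3-diol)
Product: 2 1,3-bis(methoxymethoxy)benzene
Conditions: NaH, DMF, 0 °C; MOMCl, 0 °C → rt
Reagents that add atoms: chloromethyl methyl ether (MOMCl), COCCl
Why: Williamson O-alkylation of both phenoxides; the MOM ethers protect the phenols and later direct both ortho-lithiations.

Step 2
Reactants: 2 1,3-bis(methoxymethoxy)benzene
Product: 4 3,5-bis(methoxymethoxy)phenol, via aryl pinacol boronate 3 (not isolated)
Conditions: [Ir(OMe)(cod)]2 (1.5 mol%), dtbpy (3 mol%), B2pin2, THF, 80 °C; then aq. NaOH, H2O2, 0 °C → rt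
Reagents that add atoms: hydrogen peroxide, OO
Why: Iridium-catalysed C–H borylation is sterically controlled and takes the only C–H without an ortho substituent (C5, meta to both ethers), and basic peroxide oxidises the C–B bond in the same flask (one-pot borylation/oxidation).

Step 3
Reactants: 4 3,5-bis(methoxymethoxy)phenol
Product: 5 1-methoxy-3,5-bis(methoxymethoxy)benzene
Conditions: MeI, K2CO3, acetone, 50 °C
Reagents that add atoms: iodomethane, CI
Why: Williamson methylation of the single free phenol installs the future 5-OMe group.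

Step 4
Reactants: 5 1-methoxy-3,5-bis(methoxymethoxy)benzene; 6 1-bromo-3-methylbut-2-ene (prenyl bromide)
Product: 8 5-methoxy-1,3-bis(methoxymethoxy)-2-(3-methylbut-2-en-1-yl)benzene, via aryllithium 7 (not isolated)
Conditions: n-BuLi, THF, 0 °C; then CuI (10 mol%), 6, −78 °C → rt
Reagents that add atoms: none
Why: Directed ortho-metalation occurs at the carbon flanked by the two MOM ethers (the strongest cooperative directing pair), and copper-catalysed SN2 alkylation places the prenyl group between the two oxygens that become O1 and 7-OH.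

Step 5
Reactants: 8 5-methoxy-1,3-bis(methoxymethoxy)-2-(3-methylbut-2-en-1-yl)benzene
Product: 10 2-iodo-1-methoxy-3,5-bis(methoxymethoxy)-4-(3-methylbut-2-en-1-yl)benzene, via aryllithium 9 (not isolated)
Conditions: n-BuLi, TMEDA, THF, −78 → −20 °C; then I2, −78 °C
Reagents that add atoms: iodine, II
Why: A second directed ortho-metalation at the ring position between OMOM and OMe (the two free ring positions are equivalent by symmetry) followed by iodine quench gives one aryl iodide.

Step 6
Reactants: 10 2-iodo-1-methoxy-3,5-bis(methoxymethoxy)-4-(3-methylbut-2-en-1-yl)benzene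
Product: 11 4-iodo-5-methoxy-2-(3-methylbut-2-en-1-yl)benzene-1,3-diol
Conditions: ZnBr2, n-PrSH, CH2Cl2, 0 °C
Reagents that add atoms: none
Why: Lewis-acid-promoted transfer of the methoxymethyl groups to the thiol frees both phenols without protic acid, which would risk prenyl–phenol cyclisation or protodeiodination.

Step 7
Reactants: 12 4-iodophenol
Product: 13 4-iodophenyl 2,2-dimethylpropanoate
Conditions: PivCl, K2CO3, acetone, rt
Reagents that add atoms: pivaloyl chloride, CC(C)(C)C(Cl)=O
Why: O-acylation; the pivalate survives the Heck and Lewis-acid steps and lowers the donor strength of ring B, which matters in step 11.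

Step 8
Reactants: 13 4-iodophenyl 2,2-dimethylpropanoate; 14 3,3-dimethoxyprop-1-ene (acrolein dimethyl acetal)
Product: 15 4-[(1E)-3,3-dimethoxyprop-1-en-1-yl]phenyl 2,2-dimethylpropanoate
Conditions: Pd(OAc)2 (3 mol%), n-Bu4NOAc, K2CO3, KCl, DMF, 90 °C
Reagents that add atoms: none
Why: Heck reaction of the aryl iodide with the terminal alkene; β-hydride elimination toward the benzylic side gives the (E)-cinnamaldehyde acetal with the acetal intact.

Step 9
Reactants: 11 4-iodo-5-methoxy-2-(3-methylbut-2-en-1-yl)benzene-1,3-diol; 15 4-[(1E)-3,3-dimethoxyprop-1-en-1-yl]phenyl 2,2-dimethylpropanoate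
Product: 16 4-[(2S,3S)-3-(dimethoxymethyl)-6-hydroxy-4-methoxy-7-(3-methylbut-2-en-1-yl)-2,3-dihydro-1-benzofuran-2-yl]phenyl 2,2-dimethylpropanoate
Conditions: Pd2(dba)3 (2.5 mol%), DTBM-SEGPHOS (6 mol%, its enantiomer chosen for the (2S,3S) product), Ag2CO3, PhMe, 60 °C
Reagents that add atoms: none
Why: Proposed new method: an enantioselective Heck-type oxyarylation (Larock heteroannulation) of an acyclic β-substituted styrene. Oxidative addition of the aryl iodide to zerovalent palladium and iodide abstraction by Ag+ give a cationic aryl-palladium bearing the chiral bisphosphine. Enantio-determining syn-carbopalladation of the (E)-alkene puts the aryl on the acetal-bearing carbon (sets C3) and palladium on the benzylic carbon as an η3-benzyl. C–O reductive elimination with the adjacent phenoxide on the same face closes the ring 2,3-trans (sets C2). The closest known reactions are the racemic palladium-catalysed oxyarylation of propenylbenzenes with o-iodophenols and the enantioselective heteroannulation of o-iodophenols with 1,3-dienes.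

Step 10
Reactants: 16 4-[(2S,3S)-3-(dimethoxymethyl)-6-hydroxy-4-methoxy-7-(3-methylbut-2-en-1-yl)-2,3-dihydro-1-benzofuran-2-yl]phenyl 2,2-dimethylpropanoate
Product: 17 4-[(2S,3S)-3-formyl-6-hydroxy-4-methoxy-7-(3-methylbut-2-en-1-yl)-2,3-dihydro-1-benzofuran-2-yl]phenyl 2,2-dimethylpropanoate
Conditions: PPTS (cat.), acetone–H2O (9:1), 45 °C
Reagents that add atoms: water, O
Why: Mild acetal hydrolysis leaves the benzylic ether stereocentre C2 untouched, and the epimerisable C3 stays in the more stable 2,3-trans arrangement.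

Step 11
Reactants: 17 4-[(2S,3S)-3-formyl-6-hydroxy-4-methoxy-7-(3-methylbut-2-en-1-yl)-2,3-dihydro-1-benzofuran-2-yl]phenyl 2,2-dimethylpropanoate
Product: 20 (2R,3R,4S)-7-acetoxy-3-hydroxy-5-methoxy-8-(3-methylbut-2-en-1-yl)-2-[4-(pivaloyloxy)phenyl]-3,4-dihydro-2H-chromen-4-yl acetate, via acylal 18 (not isolated), via dioxolanium triflate 19 (not isolated)
Conditions: Ac2O, Sc(OTf)3 (2 mol%), CH2Cl2, 0 °C; then 2,6-di-tert-butyl-4-methylpyridine, TMSOTf, −78 → −40 °C; then aq. NaHCO3
Reagents that add atoms: acetic anhydride, CC(=O)OC(C)=O; water, O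
Why: Proposed new method: an acetoxonium-terminated 1,2-aryl-shift ring expansion of a dihydrobenzofuran to a chroman. TMSOTf ionises acylal 18 to an α-acetoxy carbenium, to which the ring A ipso carbon (flanked by two ether oxygens) bridges as a phenonium ion. The aryl–C3 bond then breaks while the carbonyl oxygen of the new C4 acetate attacks C3 from the opposite face, giving the cis-fused 2-methyl-1,3-dioxolan-2-ylium 19; water opens it at the acetoxonium carbon to the cis hydroxy-acetate (a 3-O-acetyl isomer from acyl migration converges in step 12). C2 is untouched, C3 is inverted with O3 anti to the departing aryl (2,3-trans), and C4 is fixed cis to C3 by the five-membered acetoxonium. The closest known reactions are phenonium-mediated 1,2-aryl-shift ring expansions of 2,3-dihydrobenzofuran-3-ylmethyl sulfonates to chromans, the aryl shift to a protonated carbonyl in the aldehyde–ketone rearrangement, and Woodward cis-hydroxylation through acetoxonium ions.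

Step 12
Reactants: 20 (2R,3R,4S)-7-acetoxy-3-hydroxy-5-methoxy-8-(3-methylbut-2-en-1-yl)-2-[4-(pivaloyloxy)phenyl]-3,4-dihydro-2H-chromen-4-yl acetate
Product: 21 (2R,3S,4S)-2-(4-hydroxyphenyl)-5-methoxy-8-(3-methylbut-2-en-1-yl)-3,4-dihydro-2H-chromene-3,4,7-triol (5-O-methyl-8-prenylafzelechin-4β-ol)
Conditions: i-Bu2AlH, CH2Cl2, −78 °C; aq. KNaC4H4O6 (potassium sodium tartrate)
Reagents that add atoms: none
Why: Hydride cleaves the two acetates and the pivalate at the acyl carbons at low temperature, so no free phenoxide sits para to a benzylic acetate (which would give a quinone methide and scramble C4), and no stereocentre is touched.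

## Compound list

1 | resorcinol (benzene-1,3-diol) | Oc1cccc(O)c1 | starting material
2 | 1,3-bis(methoxymethoxy)benzene | COCOc1cccc(OCOC)c1 | intermediate
3 | 2-[3,5-bis(methoxymethoxy)phenyl]-4,4,5,5-tetramethyl-1,3,2-dioxaborolane | COCOc1cc(OCOC)cc(c1)B1OC(C)(C)C(C)(C)O1 | intermediate (not isolated)
4 | 3,5-bis(methoxymethoxy)phenol | COCOc1cc(O)cc(OCOC)c1 | intermediate
5 | 1-methoxy-3,5-bis(methoxymethoxy)benzene | COCOc1cc(OC)cc(OCOC)c1 | intermediate
6 | 1-bromo-3-methylbut-2-ene (prenyl bromide) | CC(C)=CCBr | starting material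
7 | [4-methoxy-2,6-bis(methoxymethoxy)phenyl]lithium | [Li]c1c(OCOC)cc(OC)cc1OCOC | intermediate (not isolated)
8 | 5-methoxy-1,3-bis(methoxymethoxy)-2-(3-methylbut-2-en-1-yl)benzene | COCOc1cc(OC)cc(OCOC)c1CC=C(C)C | intermediate
9 | [6-methoxy-2,4-bis(methoxymethoxy)-3-(3-methylbut-2-en-1-yl)phenyl]lithium | [Li]c1c(OC)cc(OCOC)c(CC=C(C)C)c1OCOC | intermediate (not isolated)
10 | 2-iodo-1-methoxy-3,5-bis(methoxymethoxy)-4-(3-methylbut-2-en-1-yl)benzene | COCOc1cc(OC)c(I)c(OCOC)c1CC=C(C)C | intermediate
11 | 4-iodo-5-methoxy-2-(3-methylbut-2-en-1-yl)benzene-1,3-diol | Oc1cc(OC)c(I)c(O)c1CC=C(C)C | intermediate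
12 | 4-iodophenol | Oc1ccc(I)cc1 | starting material
13 | 4-iodophenyl 2,2-dimethylpropanoate | CC(C)(C)C(=O)Oc1ccc(I)cc1 | intermediate
14 | 3,3-dimethoxyprop-1-ene (acrolein dimethyl acetal) | COC(OC)C=C | starting material
15 | 4-[(1E)-3,3-dimethoxyprop-1-en-1-yl]phenyl 2,2-dimethylpropanoate | COC(OC)/C=C/c1ccc(OC(=O)C(C)(C)C)cc1 | intermediate
16 | 4-[(2S,3S)-3-(dimethoxymethyl)-6-hydroxy-4-methoxy-7-(3-methylbut-2-en-1-yl)-2,3-dihydro-1-benzofuran-2-yl]phenyl 2,2-dimethylpropanoate (2,3-trans) | COC(OC)[C@H]1c2c(OC)cc(O)c(CC=C(C)C)c2O[C@@H]1c1ccc(OC(=O)C(C)(C)C)cc1 | intermediate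
17 | 4-[(2S,3S)-3-formyl-6-hydroxy-4-methoxy-7-(3-methylbut-2-en-1-yl)-2,3-dihydro-1-benzofuran-2-yl]phenyl 2,2-dimethylpropanoate (2,3-trans) | O=C[C@H]1c2c(OC)cc(O)c(CC=C(C)C)c2O[C@@H]1c1ccc(OC(=O)C(C)(C)C)cc1 | intermediate
18 | 4-[(2S,3S)-6-acetoxy-3-(diacetoxymethyl)-4-methoxy-7-(3-methylbut-2-en-1-yl)-2,3-dihydro-1-benzofuran-2-yl]phenyl 2,2-dimethylpropanoate | CC(=O)OC(OC(C)=O)[C@H]1c2c(OC)cc(OC(C)=O)c(CC=C(C)C)c2O[C@@H]1c1ccc(OC(=O)C(C)(C)C)cc1 | intermediate (not isolated)
19 | 2-methyl-1,3-dioxolan-2-ylium cis-fused across O3/O4 of (2R)-7-acetoxy-5-methoxy-8-(3-methylbut-2-en-1-yl)-2-[4-(pivaloyloxy)phenyl]chroman (aryl trans to O3), trifluoromethanesulfonate | COc1cc(OC(C)=O)c(CC=C(C)C)c2c1[C@@H]1O[C+](C)O[C@@H]1[C@@H](c1ccc(OC(=O)C(C)(C)C)cc1)O2.[O-]S(=O)(=O)C(F)(F)F | intermediate (not isolated)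
20 | (2R,3R,4S)-7-acetoxy-3-hydroxy-5-methoxy-8-(3-methylbut-2-en-1-yl)-2-[4-(pivaloyloxy)phenyl]-3,4-dihydro-2H-chromen-4-yl acetate (2,3-trans, 3,4-cis) | COc1cc(OC(C)=O)c(CC=C(C)C)c2c1[C@H](OC(C)=O)[C@H](O)[C@@H](c1ccc(OC(=O)C(C)(C)C)cc1)O2 | intermediate
21 | (2R,3S,4S)-2-(4-hydroxyphenyl)-5-methoxy-8-(3-methylbut-2-en-1-yl)-3,4-dihydro-2H-chromene-3,4,7-triol | COc1cc(O)c(CC=C(C)C)c2c1[C@H](O)[C@H](O)[C@@H](c1ccc(O)cc1)O2 | target

## Step count and risks

Total steps: 12. Longest linear sequence: 10 steps (steps 1–6, then 9–12); steps 7–8 make the ring B partner.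

The three steps most likely to fail:

1. Step 11 (proposed ring expansion). Three things can go wrong. The α-acetoxy carbenium may take a 1,2-hydride shift and aromatise to the benzofuran. The C2–C3 bond may migrate instead of the aryl carbon, which gives the same flavan constitution but loses 2,3-trans control. Acetate may open the acetoxonium at benzylic C4, giving the 3,4-trans diester. The fallback uses known chemistry without a ring expansion, sets out from 8 and 15 and comes back at 21. Acetal 15 is hydrolysed (aq. CF3CO2H, CH2Cl2) to 4-[(1E)-3-oxoprop-1-en-1-yl]phenyl 2,2-dimethylpropanoate F1. Organocatalytic epoxidation (H2O2, (R)-diarylprolinol trimethylsilyl ether) gives (2R,3S)-3-[4-(pivaloyloxy)phenyl]oxirane-2-carbaldehyde F2. Aryllithium 9, made from 8 as in step 5, adds to F2 at −78 °C under Felkin–Anh control to give the anti epoxy alcohol (S)-[6-methoxy-2,4-bis(methoxymethoxy)-3-(3-methylbut-2-en-1-yl)phenyl]{(2S,3S)-3-[4-(pivaloyloxy)phenyl]oxiran-2-yl}methanol F3. ZnBr2/n-PrSH frees the phenols, and catalytic camphorsulfonic acid closes ring C by 6-endo opening of the epoxide at the benzylic carbon with inversion, giving 4-[(2R,3S,4S)-3,4,7-trihydroxy-5-methoxy-8-(3-methylbut-2-en-1-yl)-3,4-dihydro-2H-chromen-2-yl]phenyl 2,2-dimethylpropanoate F4. K2CO3 in MeOH removes the pivalate to give 21.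

2. Step 9 (proposed enantioselective oxyarylation). The enantioselectivity of carbopalladation on an acyclic internal alkene may be low, and β-hydride elimination to the plain Heck product may compete. The fallback sets out from 11 and 15 and comes back at 16: the known racemic oxyarylation is run with Pd(OAc)2 and Ag2CO3 without a chiral ligand, and the enantiomers of the trans product are separated by preparative HPLC on a chiral stationary phase. This fallback makes no new compound (F0).

3. Step 5 (second ortho-lithiation). Deprotonation of the doubly activated benzylic/allylic CH2 of the prenyl group may compete with ring lithiation. The fallback sets out from 8 and comes back at 10: electrophilic aromatic iodination with N-iodosuccinimide (MeCN, −20 °C) at the single kind of free ring position, which on this tri-oxygenated ring is much faster than attack on the trisubstituted alkene. This fallback makes no new compound (F0).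

Further compounds
F1 | step 11 | 4-[(1E)-3-oxoprop-1-en-1-yl]phenyl 2,2-dimethylpropanoate | CC(C)(C)C(=O)Oc1ccc(/C=C/C=O)cc1
F2 | step 11 | (2R,3S)-3-[4-(pivaloyloxy)phenyl]oxirane-2-carbaldehyde | O=C[C@@H]1O[C@H]1c1ccc(OC(=O)C(C)(C)C)cc1
F3 | step 11 | (S)-[6-methoxy-2,4-bis(methoxymethoxy)-3-(3-methylbut-2-en-1-yl)phenyl]{(2S,3S)-3-[4-(pivaloyloxy)phenyl]oxiran-2-yl}methanol | COCOc1cc(OC)c([C@H](O)[C@@H]2O[C@H]2c2ccc(OC(=O)C(C)(C)C)cc2)c(OCOC)c1CC=C(C)C
F4 | step 11 | 4-[(2R,3S,4S)-3,4,7-trihydroxy-5-methoxy-8-(3-methylbut-2-en-1-yl)-3,4-dihydro-2H-chromen-2-yl]phenyl 2,2-dimethylpropanoate | COc1cc(O)c(CC=C(C)C)c2c1[C@H](O)[C@H](O)[C@@H](c1ccc(OC(=O)C(C)(C)C)cc1)O2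
F0 | step 9 | none | none
F0 | step 5 | none | none
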